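**Plan**
- Retrosynthesis: the last cut unmasks the C2' aldehyde (diethyl acetal) and the tertiary alcohol (triethylsilyl ether). Ring A is then cut at C6'–C1' and C3'–C2', and its C3' oxygen is traced back to a furan oxygen, giving 2-prenylfuran and an aryl ynone acetal.
- Enabling feature: ring A (C1' aroyl, C2' formyl, C3' OH, C6' prenyl) is a 4-alkylphenol whose two carbons between the alkyl and hydroxyl positions each carry a carbonyl carbon. The furan supplies C3'–C6' and the oxygen; the alkyne supplies C1' and C2'.
- The ynone is cut at the aryl–CO bond: an 8-lithio-benzodioxane plus an alkynyl Weinreb amide.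
- The benzodioxane is cut at C4a–O4 (intramolecular Ullmann coupling) and O1–C2 (Mitsunobu) to 2,6-dibromo-4-methylphenol and a glycerate; the CMe2OH group comes from the ester and MeMgBr. One bromine closes the ring, the other becomes the acylation handle.
- Forward order: side chain onto the phenol oxygen, dioxane ring, ynone, then ring A by cycloaddition/aromatisation, then deprotection.
- Stereochemistry: the only stereocentre (C2 of the benzodioxane, R) comes from methyl (S)-glycerate with inversion in the Mitsunobu step; no later step breaks a bond to it.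

Key step: step 9

Assumption: methyl (S)-glycerate is taken as a purchasable chiral-pool ester. Benzodioxane locants are used with O1 on the stereocentre C2 and the bromo/acyl carbon as C8.

Step 1
Reactants: 1 methyl (2S)-2,3-dihydroxypropanoate
Product: 2 methyl (2S)-3-[tert-butyl(dimethyl)silyl]oxy-2-hydroxypropanoate
Conditions: TBSCl (1.05 equiv), imidazole, CH2Cl2, 0 °C
Reagents that add atoms: tert-butyldimethylsilyl chloride, CC(C)(C)[Si](C)(C)Cl
Why: Selective silylation of the primary hydroxyl of a 1,2-diol by a bulky silyl chloride should leave the secondary carbinol free, and the stereocentre is not involved.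

Step 2
Reactants: 2 methyl (2S)-3-[tert-butyl(dimethyl)silyl]oxy-2-hydroxypropanoate; 3 2,6-dibromo-4-methylphenol
Product: 4 methyl (2R)-3-[tert-butyl(dimethyl)silyl]oxy-2-(2,6-dibromo-4-methylphenoxy)propanoate
Conditions: PPh3, DIAD, toluene, 0 °C → rt
Reagents that add atoms: none
Why: Mitsunobu etherification of an α-hydroxy ester with an acidic phenol proceeds by SN2 displacement of the oxyphosphonium group, so the (S)-carbinol should give the (R)-aryl ether with clean inversion, and the symmetric phenol leaves no regiochemical question.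

Step 3
Reactants: 4 methyl (2R)-3-[tert-butyl(dimethyl)silyl]oxy-2-(2,6-dibromo-4-methylphenoxy)propanoate
Product: 6 (2R)-2-(2,6-dibromo-4-methylphenoxy)-3-methylbutane-1,3-diol, via silyl ether carbinol 5 (not isolated)
Conditions: MeMgBr (3.5 equiv), THF, 0 °C → rt; then 3 M aq. HCl, rt
Reagents that add atoms: methylmagnesium bromide, C[Mg]Br
Why: Double Grignard addition converts the ester into the dimethyl carbinol, and prolonging the acidic work-up hydrolyses the primary TBS ether; the aryl bromides are inert to MeMgBr and the stereocentre is no longer enolisable once the ester is consumed.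

Step 4
Reactants: 6 (2R)-2-(2,6-dibromo-4-methylphenoxy)-3-methylbutane-1,3-diol
Product: 7 2-[(2R)-8-bromo-6-methyl-2,3-dihydro-1,4-benzodioxin-2-yl]propan-2-ol
Conditions: CuI (10 mol %), 1,10-phenanthroline (20 mol %), Cs2CO3 (2 equiv), toluene (0.05 M), 110 °C
Reagents that add atoms: none
Why: Intramolecular Ullmann-type C–O coupling of the primary alkoxide with either of the two equivalent ortho C–Br bonds closes the dioxane ring and leaves the other bromine at C8; the tertiary alcohol couples far more slowly, and no bond to C2 is broken.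

Step 5
Reactants: 7 2-[(2R)-8-bromo-6-methyl-2,3-dihydro-1,4-benzodioxin-2-yl]propan-2-ol
Product: 8 [2-[(2R)-8-bromo-6-methyl-2,3-dihydro-1,4-benzodioxin-2-yl]propan-2-yl]oxy-triethylsilane
Conditions: TESOTf, 2,6-lutidine, CH2Cl2, 0 °C
Reagents that add atoms: triethylsilyl trifluoromethanesulfonate, CC[Si](CC)(CC)OS(=O)(=O)C(F)(F)F
Why: Silyl triflate with a hindered pyridine base is the standard silylation of tertiary alcohols and masks the hydroxyl for the organolithium and Lewis acid steps.

Step 6
Reactants: 9 3,3-diethoxyprop-1-yne; 10 N-methoxy-N-methylcarbamoyl chloride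
Product: 12 4,4-diethoxy-N-methoxy-N-methylbut-2-ynamide, via lithium acetylide 11 (not isolated)
Conditions: n-BuLi, THF, −78 °C; then 10, −78 → 0 °C
Reagents that add atoms: none
Why: Deprotonation of the terminal alkyne and nucleophilic acyl substitution of the carbamoyl chloride by the acetylide is the usual route to alkynyl Weinreb amides, and the acetal is stable to base.

Step 7
Reactants: 8 [2-[(2R)-8-bromo-6-methyl-2,3-dihydro-1,4-benzodioxin-2-yl]propan-2-yl]oxy-triethylsilane; 12 4,4-diethoxy-N-methoxy-N-methylbut-2-ynamide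
Product: 15 4,4-diethoxy-1-[(2R)-6-methyl-2-(2-triethylsilyloxypropan-2-yl)-2,3-dihydro-1,4-benzodioxin-8-yl]but-2-yn-1-one, via aryllithium 13 (not isolated), via lithium hemiaminal adduct 14 (not isolated)
Conditions: n-BuLi (1.05 equiv), THF, −78 °C; then 12, −78 → −40 °C; AcOH/THF quench at −78 °C
Reagents that add atoms: none
Why: Bromine–lithium exchange ortho to an ether oxygen is fast, and Weinreb ketone synthesis through the chelated tetrahedral adduct stops at the ynone; the cold acidic quench protonates the released amine so that it should not add to the ynone.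

Step 8
Reactants: 16 furan; 17 1-bromo-3-methylbut-2-ene (prenyl bromide)
Product: 19 2-(3-methylbut-2-en-1-yl)furan, via 2-furyllithium 18 (not isolated)
Conditions: n-BuLi, THF, 0 °C (furan in excess); then 17, −78 °C → rt
Reagents that add atoms: none
Why: α-Lithiation of furan followed by SN2 alkylation with the primary allylic bromide is the established entry to 2-prenylfurans and should give the linear prenyl isomer.

Step 9
Reactants: 15 4,4-diethoxy-1-[(2R)-6-methyl-2-(2-triethylsilyloxypropan-2-yl)-2,3-dihydro-1,4-benzodioxin-8-yl]but-2-yn-1-one; 19 2-(3-methylbut-2-en-1-yl)furan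
Product: 21 [2-(diethoxymethyl)-3-hydroxy-6-(3-methylbut-2-en-1-yl)phenyl][(2R)-6-methyl-2-(2-triethylsilyloxypropan-2-yl)-2,3-dihydro-1,4-benzodioxin-8-yl]methanone, via oxanorbornadiene 20 (not isolated)
Conditions: 19 (3 equiv), Me2AlCl (2 equiv), CH2Cl2, −78 → 0 °C; aq. Rochelle salt/NaHCO3 work-up
Reagents that add atoms: none
Why: Me2AlCl binds the aryl ketone (helped by the neighbouring ring oxygen O1), lowering the alkyne LUMO and placing its largest coefficient on the acetal-bearing carbon, so the unsubstituted, most nucleophilic furan α-carbon bonds there (C3'–C2') while the prenylated α-carbon bonds to the acyl-bearing carbon (C6'–C1') in an asynchronous [4+2] cycloaddition that gives oxanorbornadiene 20. Ring A is closed in this intermolecular cycloaddition, its six carbons being the four furan carbons and the two alkyne carbons. Aluminium-assisted heterolysis of the bridging C–O bond at the tertiary, doubly allylic, prenyl-bearing bridgehead then gives a cyclohexadienyl cation that loses the proton of the other bridgehead, so the furan oxygen ends as the C3' hydroxyl and the irreversible aromatisation pulls the otherwise reversible furan cycloaddition forward. The closest known reaction type is the Lewis-acid-promoted Diels–Alder reaction of 2-alkylfurans with acetylenic esters and ketones followed by oxanorbornadiene-to-phenol isomerisation, which gives 4-alkylphenols with the carbonyl group ortho to the alkyl group. No stereocentre remains from this step (the two bridgehead centres of 20 vanish on aromatisation) and C2 of the benzodioxane is remote and untouched. The step needs regiocontrol in both the cycloaddition and the bridge opening, secured by the ketone polarisation and the tertiary bridgehead, and chemoselectivity towards the acetal, the silyl ether and the prenyl group, for which a mild, proton-scavenging aluminium reagent at low temperature is chosen.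

Step 10
Reactants: 21 [2-(diethoxymethyl)-3-hydroxy-6-(3-methylbut-2-en-1-yl)phenyl][(2R)-6-methyl-2-(2-triethylsilyloxypropan-2-yl)-2,3-dihydro-1,4-benzodioxin-8-yl]methanone
Product: 22 6-hydroxy-2-[(2R)-2-(2-hydroxypropan-2-yl)-6-methyl-2,3-dihydro-1,4-benzodioxine-8-carbonyl]-3-(3-methylbut-2-en-1-yl)benzaldehyde
Conditions: 1 M aq. HCl, THF, rt
Reagents that add atoms: water, O
Why: Acid-catalysed acetal hydrolysis and silyl ether hydrolysis should occur in one operation under dilute acid, which the prenyl group, the tertiary alcohol and the stereocentre tolerate at room temperature.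

**Compound list**
1 | methyl (2S)-2,3-dihydroxypropanoate | COC(=O)[C@@H](O)CO | starting material
2 | methyl (2S)-3-[tert-butyl(dimethyl)silyl]oxy-2-hydroxypropanoate | COC(=O)[C@@H](O)CO[Si](C)(C)C(C)(C)C | intermediate
3 | 2,6-dibromo-4-methylphenol | Cc1cc(Br)c(O)c(Br)c1 | starting material
4 | methyl (2R)-3-[tert-butyl(dimethyl)silyl]oxy-2-(2,6-dibromo-4-methylphenoxy)propanoate | COC(=O)[C@H](Oc1c(Br)cc(C)cc1Br)CO[Si](C)(C)C(C)(C)C | intermediate
5 | (3R)-4-[tert-butyl(dimethyl)silyl]oxy-3-(2,6-dibromo-4-methylphenoxy)-2-methylbutan-2-ol | CC(C)(O)[C@H](Oc1c(Br)cc(C)cc1Br)CO[Si](C)(C)C(C)(C)C | intermediate (not isolated)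
6 | (2R)-2-(2,6-dibromo-4-methylphenoxy)-3-methylbutane-1,3-diol | CC(C)(O)[C@H](Oc1c(Br)cc(C)cc1Br)CO | intermediate
7 | 2-[(2R)-8-bromo-6-methyl-2,3-dihydro-1,4-benzodioxin-2-yl]propan-2-ol | CC(C)(O)[C@H]1COc2cc(C)cc(Br)c2O1 | intermediate
8 | [2-[(2R)-8-bromo-6-methyl-2,3-dihydro-1,4-benzodioxin-2-yl]propan-2-yl]oxy-triethylsilane | CC[Si](CC)(CC)OC(C)(C)[C@H]1COc2cc(C)cc(Br)c2O1 | intermediate
9 | 3,3-diethoxyprop-1-yne | CCOC(OCC)C#C | starting material
10 | N-methoxy-N-methylcarbamoyl chloride | CON(C)C(Cl)=O | starting material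
11 | (3,3-diethoxyprop-1-yn-1-yl)lithium | [Li]C#CC(OCC)OCC | intermediate (not isolated)
12 | 4,4-diethoxy-N-methoxy-N-methylbut-2-ynamide | CCOC(OCC)C#CC(=O)N(C)OC | intermediate
13 | [(2R)-6-methyl-2-(2-triethylsilyloxypropan-2-yl)-2,3-dihydro-1,4-benzodioxin-8-yl]lithium | CC[Si](CC)(CC)OC(C)(C)[C@H]1COc2cc(C)cc([Li])c2O1 | intermediate (not isolated)
14 | lithium 4,4-diethoxy-1-[methoxy(methyl)amino]-1-[(2R)-6-methyl-2-(2-triethylsilyloxypropan-2-yl)-2,3-dihydro-1,4-benzodioxin-8-yl]but-2-yn-1-olate (either configuration at the new carbon) | CCOC(OCC)C#CC(O[Li])(N(C)OC)c1cc(C)cc2c1O[C@@H](C(C)(C)O[Si](CC)(CC)CC)CO2 | intermediate (not isolated)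
15 | 4,4-diethoxy-1-[(2R)-6-methyl-2-(2-triethylsilyloxypropan-2-yl)-2,3-dihydro-1,4-benzodioxin-8-yl]but-2-yn-1-one | CCOC(OCC)C#CC(=O)c1cc(C)cc2c1O[C@@H](C(C)(C)O[Si](CC)(CC)CC)CO2 | intermediate
16 | furan | c1ccoc1 | starting material
17 | 1-bromo-3-methylbut-2-ene | CC(C)=CCBr | starting material
18 | furan-2-yllithium | [Li]c1ccco1 | intermediate (not isolated)
19 | 2-(3-methylbut-2-en-1-yl)furan | CC(C)=CCc1ccco1 | intermediate
20 | [3-(diethoxymethyl)-1-(3-methylbut-2-en-1-yl)-7-oxabicyclo[2.2.1]hepta-2,5-dien-2-yl][(2R)-6-methyl-2-(2-triethylsilyloxypropan-2-yl)-2,3-dihydro-1,4-benzodioxin-8-yl]methanone (both bridgehead configurations) | CC(C)=CCC12C=CC(O1)C(C(OCC)OCC)=C2C(=O)c1cc(C)cc2c1O[C@@H](C(C)(C)O[Si](CC)(CC)CC)CO2 | intermediate (not isolated)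
21 | [2-(diethoxymethyl)-3-hydroxy-6-(3-methylbut-2-en-1-yl)phenyl][(2R)-6-methyl-2-(2-triethylsilyloxypropan-2-yl)-2,3-dihydro-1,4-benzodioxin-8-yl]methanone | CC(C)=CCc1ccc(O)c(C(OCC)OCC)c1C(=O)c1cc(C)cc2c1O[C@@H](C(C)(C)O[Si](CC)(CC)CC)CO2 | intermediate
22 | 6-hydroxy-2-[(2R)-2-(2-hydroxypropan-2-yl)-6-methyl-2,3-dihydro-1,4-benzodioxine-8-carbonyl]-3-(3-methylbut-2-en-1-yl)benzaldehyde | CC(C)=CCc1ccc(O)c(C=O)c1C(=O)c1cc(C)cc2c1O[C@@H](C(C)(C)O)CO2 | target

Total step count: 10. Longest linear sequence: 8 steps (steps 1, 2, 3, 4, 5, 7, 9, 10).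

**Steps most likely to fail**

Step 9. The Lewis acid may ionise the diethyl acetal instead of activating the ketone, which would reverse the alkyne polarisation or let the resulting oxocarbenium ion alkylate excess furan. The furan may also add to the ynone as a conjugate hydroarylation without ring closure, the ring oxygen O1 may attack the activated alkyne, or the cycloaddition of the internal ynone may revert faster than the bridge opens. The fallback carries the formyl carbon at the alcohol oxidation level, where no ionisable acetal is present and a stronger aluminium Lewis acid (MeAlCl2) can be used. It sets out from 8. Commercial tert-butyldimethyl(prop-2-yn-1-yloxy)silane would be lithiated with n-BuLi and acylated with 10 to give 4-[tert-butyl(dimethyl)silyl]oxy-N-methoxy-N-methylbut-2-ynamide F1. Aryllithium 13, generated from 8 as in step 7, should add to F1 to give 4-[tert-butyl(dimethyl)silyl]oxy-1-[(2R)-6-methyl-2-(2-triethylsilyloxypropan-2-yl)-2,3-dihydro-1,4-benzodioxin-8-yl]but-2-yn-1-one F2. The same cycloaddition/aromatisation with 19 should give [2-[[tert-butyl(dimethyl)silyl]oxymethyl]-3-hydroxy-6-(3-methylbut-2-en-1-yl)phenyl][(2R)-6-methyl-2-(2-triethylsilyloxypropan-2-yl)-2,3-dihydro-1,4-benzodioxin-8-yl]methanone F3. HF·pyridine in THF would remove both silyl groups to give [3-hydroxy-2-(hydroxymethyl)-6-(3-methylbut-2-en-1-yl)phenyl][(2R)-2-(2-hydroxypropan-2-yl)-6-methyl-2,3-dihydro-1,4-benzodioxin-8-yl]methanone F4, which may sit partly as its cyclic hemiketal. MnO2 in CH2Cl2 should then oxidise only the benzylic alcohol, and the route is rejoined at 22.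

Step 7. The liberated N,O-dimethylhydroxylamine may add to the ynone during work-up, or the aryllithium may add in a conjugate sense or deprotonate the amide. The fallback builds the ketone by addition and oxidation and sets out from 8. Aryllithium 13 would be quenched with DMF to give (2R)-6-methyl-2-(2-triethylsilyloxypropan-2-yl)-2,3-dihydro-1,4-benzodioxine-8-carbaldehyde F5. Addition of lithium acetylide 11 (from 9 and n-BuLi) should give 4,4-diethoxy-1-[(2R)-6-methyl-2-(2-triethylsilyloxypropan-2-yl)-2,3-dihydro-1,4-benzodioxin-8-yl]but-2-yn-1-ol F6 as a mixture of carbinol epimers, which does not matter. Oxidation with MnO2 or Dess–Martin periodinane rejoins the route at 15.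

Step 2. The doubly ortho-brominated phenol may be too hindered to displace the oxyphosphonium intermediate, so that alkylation of the reduced azodicarboxylate or elimination takes over. The fallback separates activation from displacement and sets out from 2. Tf2O and 2,6-lutidine in CH2Cl2 at −78 °C would give methyl (2S)-3-[tert-butyl(dimethyl)silyl]oxy-2-(trifluoromethylsulfonyloxy)propanoate F7. SN2 displacement by the potassium phenoxide of 3 (K2CO3, MeCN, 0 °C → rt) should proceed with the same inversion and rejoin the route at 4.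

**Further compounds**
F1 | step 9 | 4-[tert-butyl(dimethyl)silyl]oxy-N-methoxy-N-methylbut-2-ynamide | CON(C)C(=O)C#CCO[Si](C)(C)C(C)(C)C
F2 | step 9 | 4-[tert-butyl(dimethyl)silyl]oxy-1-[(2R)-6-methyl-2-(2-triethylsilyloxypropan-2-yl)-2,3-dihydro-1,4-benzodioxin-8-yl]but-2-yn-1-one | CC(C)(C)[Si](C)(C)OCC#CC(=O)c1cc(C)cc2c1O[C@@H](C(C)(C)O[Si](CC)(CC)CC)CO2
F3 | step 9 | [2-[[tert-butyl(dimethyl)silyl]oxymethyl]-3-hydroxy-6-(3-methylbut-2-en-1-yl)phenyl][(2R)-6-methyl-2-(2-triethylsilyloxypropan-2-yl)-2,3-dihydro-1,4-benzodioxin-8-yl]methanone | CC(C)=CCc1ccc(O)c(CO[Si](C)(C)C(C)(C)C)c1C(=O)c1cc(C)cc2c1O[C@@H](C(C)(C)O[Si](CC)(CC)CC)CO2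
F4 | step 9 | [3-hydroxy-2-(hydroxymethyl)-6-(3-methylbut-2-en-1-yl)phenyl][(2R)-2-(2-hydroxypropan-2-yl)-6-methyl-2,3-dihydro-1,4-benzodioxin-8-yl]methanone | CC(C)=CCc1ccc(O)c(CO)c1C(=O)c1cc(C)cc2c1O[C@@H](C(C)(C)O)CO2
F5 | step 7 | (2R)-6-methyl-2-(2-triethylsilyloxypropan-2-yl)-2,3-dihydro-1,4-benzodioxine-8-carbaldehyde | CC[Si](CC)(CC)OC(C)(C)[C@H]1COc2cc(C)cc(C=O)c2O1
F6 | step 7 | 4,4-diethoxy-1-[(2R)-6-methyl-2-(2-triethylsilyloxypropan-2-yl)-2,3-dihydro-1,4-benzodioxin-8-yl]but-2-yn-1-ol | CCOC(OCC)C#CC(O)c1cc(C)cc2c1O[C@@H](C(C)(C)O[Si](CC)(CC)CC)CO2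
F7 | step 2 | methyl (2S)-3-[tert-butyl(dimethyl)silyl]oxy-2-(trifluoromethylsulfonyloxy)propanoate | COC(=O)[C@@H](OS(=O)(=O)C(F)(F)F)CO[Si](C)(C)C(C)(C)C
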